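Ring B is disconnected at two bonds, C9a–C9 and C5–C6. This exploits the fact that C9a of ring A and the spiro carbon C5 of ring C are both latent nucleophilic carbons of one biaryl, joined by the chain C9 to C6 whose trans-dimethyl core is C2-symmetric, so its ends are interchangeable. In one flask an aryllithium/phenoxide dianion is alkylated twice by an enantiopure cyclic sulfate, first at C9a, then at C5 with dearomatisation, closing the seven-membered ring and unveiling the dienone. The precursor is a 2-bromobiaryl with a free para-phenol flanked by two methoxy groups. Benzylic acetoxylation at C9 finishes the route.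

Key step: step 6

Numbering: ring A = C1 (H), C2 to C4 (OMe), C4a, C9a. Ring B = C4a, C5 (spiro), C6, C7, C8, C9, C9a. Ring C = C5, C2', C3' (OMe), C4' (C=O), C5' (OMe), C6'.
Assumption: pinacol boronate 3 is taken to be a catalogue compound, so the phenol needs no protection.
Remark on descriptors: the two methyl-bearing centres keep the same spatial arrangement throughout. 2S,3S in 7 to 10 reads 7R,8R in 14 and 7R,8S in 16 only because substituent priorities change. In 16 the C7 and C8 methyl groups are trans, and the C8 methyl and C9 acetate are trans.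

Step 1
Reactants: 1 5-bromo-1,2,3-trimethoxybenzene
Product: 2 1-bromo-2-iodo-3,4,5-trimethoxybenzene
Conditions: NIS (1.05 equiv), CF3CO2H (0.3 equiv), MeCN, rt, dark
Reagents that add atoms: N-iodosuccinimide, O=C1CCC(=O)N1I
Why: Electrophilic aromatic iodination with acid-activated NIS, in which the two free ring positions of 1 are equivalent and each is ortho and para to a methoxy group, so only one mono-iodide can form and iodine ends up between bromine and methoxy.

Step 2
Reactants: 2 1-bromo-2-iodo-3,4,5-trimethoxybenzene; 3 2,6-dimethoxy-4-(4,4,5,5-tetramethyl-1,3,2-dioxaborolan-2-yl)phenol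
Product: 4 4-(6-bromo-2,3,4-trimethoxyphenyl)-2,6-dimethoxyphenol
Conditions: Pd(PPh3)4 (5 mol %), K2CO3 (3 equiv), 1,4-dioxane/H2O, degassed, 85 °C
Reagents that add atoms: none
Why: Suzuki–Miyaura coupling, in which zerovalent palladium inserts into the carbon–iodine bond much faster than into the carbon–bromine bond, the boronate has no ortho substituent and free phenol boronates couple under aqueous carbonate, so the bromine at C9a survives and no protecting group is needed.

Step 3
Reactants: 5 (R)-4-benzyl-3-propionyloxazolidin-2-one (two molecules)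
Product: 7 (2S,3S)-1,4-bis[(4R)-4-benzyl-2-oxo-1,3-oxazolidin-3-yl]-2,3-dimethylbutane-1,4-dione, via lithium Z-enolate 6 (not isolated)
Conditions: LDA (1.05 equiv), THF, −78 °C; then CuCl2 (1.1 equiv), DMF/THF, −78 °C to rt; chromatography, recrystallisation
Reagents that add atoms: none
Why: Oxidative enolate homocoupling, known for N-acyl oxazolidinones, in which one-electron oxidation of the chelated Z-enolate gives metal-bound α-radicals that join through the face away from the benzyl group, so both new centres are S, and the C2-symmetric dimer is freed from minor diastereomers by crystallisation.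

Step 4
Reactants: 7 (2S,3S)-1,4-bis[(4R)-4-benzyl-2-oxo-1,3-oxazolidin-3-yl]-2,3-dimethylbutane-1,4-dione
Product: 8 (2S,3S)-2,3-dimethylbutane-1,4-diol
Conditions: LiBH4 (3 equiv), H2O (2 equiv), Et2O/THF, 0 °C to rt
Reagents that add atoms: none
Why: Reductive cleavage of N-acyl oxazolidinones with borohydride, in which hydride attacks the exocyclic imide carbonyls without enolisation, so both α-centres are retained and the auxiliary is recovered.

Step 5
Reactants: 8 (2S,3S)-2,3-dimethylbutane-1,4-diol
Product: 10 (5S,6S)-5,6-dimethyl-1,3,2-dioxathiepane 2,2-dioxide, via cyclic sulfite 9 (not isolated)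
Conditions: SOCl2 (1.3 equiv), CH2Cl2, reflux; concentrate; RuCl3·3H2O (0.5 mol %), NaIO4 (1.5 equiv), MeCN/CH2Cl2/H2O, 0 °C
Reagents that add atoms: thionyl chloride, O=S(Cl)Cl; sodium periodate, [Na+].[O-]I(=O)(=O)=O
Why: Standard two-stage cyclic sulfate synthesis (sulfite formation, then ruthenium-catalysed periodate oxidation), established for 1,4-diols, which touches no bond at the stereocentres and passes through a single sulfite because the diol is C2-symmetric.

Step 6
Reactants: 4 4-(6-bromo-2,3,4-trimethoxyphenyl)-2,6-dimethoxyphenol; 10 (5S,6S)-5,6-dimethyl-1,3,2-dioxathiepane 2,2-dioxide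
Product: 14 (7R,8R)-2,3,3',4,5'-pentamethoxy-7,8-dimethyl-6,7,8,9-tetrahydrospiro[benzo[7]annulene-5,1'-cyclohexane]-2',5'-dien-4'-one, via lithium phenoxide 11 (not isolated), via dilithio biaryl 12 (not isolated), via lithium alkyl sulfate 13 (not isolated)
Conditions: n-BuLi (1.0 equiv), THF, −78 °C; t-BuLi (2.0 equiv), −78 °C; 10 (1.0 equiv), −78 to 0 °C; dilute with THF (about 5 mM), KOtBu (1.1 equiv), 18-crown-6 (1.1 equiv), 65 °C
Reagents that add atoms: none
Why: Proposed new method: after deprotonation and lithium–bromine exchange (t-BuLi is chosen so that no alkylating butyl bromide stays in the flask), the aryllithium carbon C9a of 12 opens 10 by SN2 attack at a CH2 group, forming C9a–C9 and leaving sulfate monoester 13; about one equivalent of KOtBu then swaps lithium for potassium on the phenoxide (the alkoxide is parked as weakly basic LiOtBu), and dilution and heat let the para carbon C5 expel sulfate from C6, forming C5–C6 with dearomatisation to the dienone. The closest known reaction types are the double displacement of 1,4-diol cyclic sulfates by dianionic nucleophiles (phospholane synthesis, malonate cyclopropanation), the opening of cyclic sulfates by organolithiums and the Ar1-type para-alkylation of phenoxides by tethered halides or sulfonates, whereas a phenoxide carbon displacing an alkyl sulfate anion and the merger into one flask are untested. Ring B closes in the 7-exo-tet mode, helped by the nearly perpendicular biaryl, which directs the π lobe of C5 towards the chain on C9a. No stereocentre is created, since both displacements occur at CH2 carbons so that C7 and C8 keep the configuration of 10, and C5 is not stereogenic because the two arms of ring C are identical. The step needs C9a to react first and C5 second, which is secured by the very large difference in nucleophilicity between aryllithium and lithium phenoxide at low temperature and by the fall in leaving-group ability from cyclic sulfate to sulfate monoanion, while the equivalent ends of 10 rule out regioisomers. Internal O-alkylation would require a strained para-bridged ring, so only intermolecular O-alkylation can compete, and high dilution suppresses it.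

Step 7
Reactants: 14 (7R,8R)-2,3,3',4,5'-pentamethoxy-7,8-dimethyl-6,7,8,9-tetrahydrospiro[benzo[7]annulene-5,1'-cyclohexane]-2',5'-dien-4'-one
Product: 16 (7R,8S,9R)-2,3,3',4,5'-pentamethoxy-7,8-dimethyl-4'-oxo-6,7,8,9-tetrahydrospiro[benzo[7]annulene-5,1'-cyclohexane]-2',5'-dien-9-yl acetate, via C9 benzylic cation 15 (not isolated)
Conditions: DDQ (1.2 equiv), AcOH, rt to 50 °C
Reagents that add atoms: acetic acid, CC(=O)O
Why: DDQ-mediated benzylic acetoxylation (hydride abstraction, then solvent capture), in which C9 is the only benzylic CH2 and lies para to the C3 methoxy group, the electron-poor dienone is inert to DDQ, the acetate resists over-oxidation, and acetic acid should add to planar cation 15 on the face opposite the neighbouring C8 methyl group to give the 8,9-trans (9R) acetate.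

Compound list
1 | 5-bromo-1,2,3-trimethoxybenzene | COc1cc(Br)cc(OC)c1OC | starting material
2 | 1-bromo-2-iodo-3,4,5-trimethoxybenzene | COc1cc(Br)c(I)c(OC)c1OC | intermediate
3 | 2,6-dimethoxy-4-(4,4,5,5-tetramethyl-1,3,2-dioxaborolan-2-yl)phenol | COc1cc(cc(OC)c1O)B1OC(C)(C)C(C)(C)O1 | starting material
4 | 4-(6-bromo-2,3,4-trimethoxyphenyl)-2,6-dimethoxyphenol | Oc1c(OC)cc(cc1OC)-c1c(Br)cc(OC)c(OC)c1OC | intermediate
5 | (R)-4-benzyl-3-propionyloxazolidin-2-one | CCC(=O)N1[C@H](Cc2ccccc2)COC1=O | starting material
6 | lithium Z-enolate of 5 | [Li+].C/C=C(\[O-])N1[C@H](Cc2ccccc2)COC1=O | intermediate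
7 | (2S,3S)-1,4-bis[(4R)-4-benzyl-2-oxo-1,3-oxazolidin-3-yl]-2,3-dimethylbutane-1,4-dione | O=C1OC[C@@H](Cc2ccccc2)N1C(=O)[C@@H](C)[C@H](C)C(=O)N1[C@H](Cc2ccccc2)COC1=O | intermediate
8 | (2S,3S)-2,3-dimethylbutane-1,4-diol | OC[C@@H](C)[C@H](C)CO | intermediate
9 | (5S,6S)-5,6-dimethyl-1,3,2-dioxathiepane 2-oxide | O=S1OC[C@@H](C)[C@H](C)CO1 | intermediate
10 | (5S,6S)-5,6-dimethyl-1,3,2-dioxathiepane 2,2-dioxide | O=S1(=O)OC[C@@H](C)[C@H](C)CO1 | intermediate
11 | lithium 4-(6-bromo-2,3,4-trimethoxyphenyl)-2,6-dimethoxyphenoxide | [Li+].[O-]c1c(OC)cc(cc1OC)-c1c(Br)cc(OC)c(OC)c1OC | intermediate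
12 | lithium 4-(6-lithio-2,3,4-trimethoxyphenyl)-2,6-dimethoxyphenoxide | [Li+].[O-]c1c(OC)cc(cc1OC)-c1c([Li])cc(OC)c(OC)c1OC | intermediate
13 | dilithium (2S,3R)-4-[2-(3,5-dimethoxy-4-oxidophenyl)-3,4,5-trimethoxyphenyl]-2,3-dimethylbutyl sulfate | [Li+].[Li+].[O-]c1c(OC)cc(cc1OC)-c1c(C[C@@H](C)[C@H](C)COS(=O)(=O)[O-])cc(OC)c(OC)c1OC | intermediate
14 | (7R,8R)-2,3,3',4,5'-pentamethoxy-7,8-dimethyl-6,7,8,9-tetrahydrospiro[benzo[7]annulene-5,1'-cyclohexane]-2',5'-dien-4'-one | COC1=CC2(C=C(OC)C1=O)C[C@@H](C)[C@H](C)Cc1cc(OC)c(OC)c(OC)c12 | intermediate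
15 | C9 benzylic cation derived from 14 | COC1=CC2(C=C(OC)C1=O)C[C@@H](C)[C@H](C)[CH+]c1cc(OC)c(OC)c(OC)c12 | intermediate
16 | (7R,8S,9R)-2,3,3',4,5'-pentamethoxy-7,8-dimethyl-4'-oxo-6,7,8,9-tetrahydrospiro[benzo[7]annulene-5,1'-cyclohexane]-2',5'-dien-9-yl acetate | COC1=CC2(C=C(OC)C1=O)C[C@@H](C)[C@H](C)[C@@H](OC(C)=O)c1cc(OC)c(OC)c(OC)c12 | target

Total step count: 7. Longest linear sequence: 5 steps (steps 3, 4, 5, 6, 7). The biaryl branch needs 4 steps (1, 2, 6, 7).

Steps most likely to fail

Step 6. The aryllithium may be protonated or may attack sulfur instead of carbon. The second displacement may also be too slow, because a sulfate monoanion is a poor leaving group. In that case intermolecular O-alkylation, oligomerisation or base-induced elimination would take over. The fallback runs the two alkylations separately and uses a better leaving group for the second one. It sets out from 4 and 10.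
- Dianion 12 is made as in step 6 and only the first alkylation is carried out.
- Crude 13 is hydrolysed (catalytic H2SO4, H2O, THF) to (2S,3R)-4-[2-(4-hydroxy-3,5-dimethoxyphenyl)-3,4,5-trimethoxyphenyl]-2,3-dimethylbutan-1-ol F1.
- An Appel-type iodination (PPh3, I2, imidazole, CH2Cl2) converts only the primary alcohol, giving 4-{6-[(2R,3S)-4-iodo-2,3-dimethylbutyl]-2,3,4-trimethoxyphenyl}-2,6-dimethoxyphenol F2.
- KOtBu in t-BuOH/THF at high dilution then effects the known Ar1-type spirocyclisation with iodide as the leaving group, which returns to the route at 14.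

Step 7. Capture of the planar cation may show poor facial selectivity. Proton loss from C8 or acid-induced dienone–phenol rearrangement may also compete. The fallback sets C9 by an SN2 inversion instead of relying on cation capture. It sets out from 14.
- The acetoxylation is run as in step 7 and the two C9 epimers are separated.
- The unwanted (7R,8S,9S)-2,3,3',4,5'-pentamethoxy-7,8-dimethyl-4'-oxo-6,7,8,9-tetrahydrospiro[benzo[7]annulene-5,1'-cyclohexane]-2',5'-dien-9-yl acetate F3 is cleaved (K2CO3, MeOH, 0 °C) to (7R,8S,9S)-9-hydroxy-2,3,3',4,5'-pentamethoxy-7,8-dimethyl-6,7,8,9-tetrahydrospiro[benzo[7]annulene-5,1'-cyclohexane]-2',5'-dien-4'-one F4.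
- A Mitsunobu reaction with acetic acid (PPh3, DIAD, THF) inverts C9 and returns to the route at 16.

Step 3. The radical coupling may suffer from weak diastereocontrol, α-chlorination or simple re-protonation of the enolate. The fallback forms the central bond by a polar alkylation instead. It sets out from 5.
- Enolate 6 is alkylated with commercial ethyl (S)-2-(trifluoromethylsulfonyloxy)propanoate. The lactate carbon is inverted and the auxiliary controls the enolate carbon. This is a known route to 2,3-disubstituted succinates.
- The product is ethyl (2S,3S)-4-[(4R)-4-benzyl-2-oxo-1,3-oxazolidin-3-yl]-2,3-dimethyl-4-oxobutanoate F5.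
- LiBH4 in THF reduces both the ester and the imide of F5, which returns to the route at 8.

Further compounds
F1 | step 6 | (2S,3R)-4-[2-(4-hydroxy-3,5-dimethoxyphenyl)-3,4,5-trimethoxyphenyl]-2,3-dimethylbutan-1-ol | Oc1c(OC)cc(cc1OC)-c1c(C[C@@H](C)[C@H](C)CO)cc(OC)c(OC)c1OC
F2 | step 6 | 4-{6-[(2R,3S)-4-iodo-2,3-dimethylbutyl]-2,3,4-trimethoxyphenyl}-2,6-dimethoxyphenol | Oc1c(OC)cc(cc1OC)-c1c(C[C@@H](C)[C@H](C)CI)cc(OC)c(OC)c1OC
F3 | step 7 | (7R,8S,9S)-2,3,3',4,5'-pentamethoxy-7,8-dimethyl-4'-oxo-6,7,8,9-tetrahydrospiro[benzo[7]annulene-5,1'-cyclohexane]-2',5'-dien-9-yl acetate | COC1=CC2(C=C(OC)C1=O)C[C@@H](C)[C@H](C)[C@H](OC(C)=O)c1cc(OC)c(OC)c(OC)c12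
F4 | step 7 | (7R,8S,9S)-9-hydroxy-2,3,3',4,5'-pentamethoxy-7,8-dimethyl-6,7,8,9-tetrahydrospiro[benzo[7]annulene-5,1'-cyclohexane]-2',5'-dien-4'-one | COC1=CC2(C=C(OC)C1=O)C[C@@H](C)[C@H](C)[C@H](O)c1cc(OC)c(OC)c(OC)c12
F5 | step 3 | ethyl (2S,3S)-4-[(4R)-4-benzyl-2-oxo-1,3-oxazolidin-3-yl]-2,3-dimethyl-4-oxobutanoate | CCOC(=O)[C@@H](C)[C@H](C)C(=O)N1[C@H](Cc2ccccc2)COC1=O
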